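**Strategy.** The lactone (oxolan-2-one numbering: O1, C2 carbonyl, C3, C4, C5; C7' is the carbinol carbon) is cut at O1–C5. Stripped of the C3 benzyl group, the ring atoms C2, C3, C4 and C5 are a 3-substituted cyclobutanone with O1 slipped in between C2 and C5; C3 and C5 are then like CH2 groups, and C4 is a stereocentre only because one of them bears oxygen. A catalytic asymmetric Baeyer–Villiger oxidation of such a cyclobutanone, which already carries the (R)-silyloxy carbinol C7', lets one CH2 migrate to oxygen: this forms O1–C5, closes the γ-lactone and sets C4 at once. Trans-selective C3 benzylation and deprotection finish the route.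

Key step: step 5

Assumption: compounds 1, 2 and 11 are taken as commercially available, and in step 5 the ligand antipode is the one that gives the 4R lactone, since the sense of group selection for this substrate cannot be predicted with certainty.

**Step 1**
Reactants: 1 1-(benzyloxy)-4-bromo-2-methoxybenzene; 2 3-methylidenecyclobutane-1-carbonitrile
Product: 5 [4-(benzyloxy)-3-methoxyphenyl](3-methylidenecyclobutyl)methanone, via arylmagnesium bromide 3 (not isolated), via bromomagnesium ketimide 4 (not isolated)
Conditions: Mg, THF, 50 °C; then 2, CuBr (cat.), THF, reflux; then 1 M HCl, 0 °C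
Reagents that add atoms: water, O
Why: Grignard addition to a nitrile stops at the magnesium ketimide, which cannot take up a second aryl group, and mild acid hydrolysis should give the aryl ketone without moving the exocyclic alkene; no stereocentre is formed.

**Step 2**
Reactants: 5 [4-(benzyloxy)-3-methoxyphenyl](3-methylidenecyclobutyl)methanone
Product: 6 (R)-[4-(benzyloxy)-3-methoxyphenyl](3-methylidenecyclobutyl)methanol
Conditions: (S)-2-methyl-CBS-oxazaborolidine (20 mol %), catecholborane, toluene, −78 °C; aq. NaOH work-up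
Reagents that add atoms: none
Why: Corey–Bakshi–Shibata reduction, in which the oxazaborolidine binds the carbonyl anti to the aryl group (the larger substituent) and delivers hydride to the Si face to set C7' as R; catecholborane is chosen because it should leave the 1,1-disubstituted alkene alone.

**Step 3**
Reactants: 6 (R)-[4-(benzyloxy)-3-methoxyphenyl](3-methylidenecyclobutyl)methanol
Product: 7 {(R)-[4-(benzyloxy)-3-methoxyphenyl](3-methylidenecyclobutyl)methoxy}(tert-butyl)dimethylsilane
Conditions: TBSCl, imidazole, DMF, rt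
Reagents that add atoms: tert-butyldimethylsilyl chloride, CC(C)(C)[Si](C)(C)Cl
Why: Standard silyl ether formation at oxygen only, so the C7' configuration is retained and the carbinol is masked for the later enolate step.

**Step 4**
Reactants: 7 {(R)-[4-(benzyloxy)-3-methoxyphenyl](3-methylidenecyclobutyl)methoxy}(tert-butyl)dimethylsilane
Product: 8 3-{(R)-[4-(benzyloxy)-3-methoxyphenyl][(tert-butyldimethylsilyl)oxy]methyl}cyclobutan-1-one
Conditions: OsO4 (2 mol %), NaIO4, 2,6-lutidine, dioxane/H2O, rt
Reagents that add atoms: sodium periodate (terminal oxidant), [Na+].[O-]I(=O)(=O)=O; osmium tetroxide (oxygen carrier), O=[Os](=O)(=O)=O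
Why: Lemieux–Johnson oxidation (dihydroxylation, then periodate cleavage) should unveil the cyclobutanone from the exocyclic alkene while the arene, benzyl ether and silyl ether stay untouched; the ring keeps a mirror plane, so no new stereocentre arises.

**Step 5**
Reactants: 8 3-{(R)-[4-(benzyloxy)-3-methoxyphenyl][(tert-butyldimethylsilyl)oxy]methyl}cyclobutan-1-one
Product: 10 (4R)-4-{(R)-[4-(benzyloxy)-3-methoxyphenyl][(tert-butyldimethylsilyl)oxy]methyl}oxolan-2-one, via Criegee adduct 9 (not isolated)
Conditions: Sc(OTf)3 (10 mol %), chiral N,N'-dioxide ligand (pipecolic acid-derived bis(2,6-diisopropylanilide), 10 mol %), mCPBA, Al(OiPr)3, EtOAc, −20 °C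
Reagents that add atoms: meta-chloroperbenzoic acid, OOC(=O)c1cccc(Cl)c1
Why: Asymmetric Baeyer–Villiger oxidation: the peracid adds to the scandium-activated strained carbonyl to give Criegee adduct 9, and the ring CH2 held antiperiplanar to the O–O bond migrates from carbon to oxygen with loss of 3-chlorobenzoate, which forms the O1–C5 bond. The closest known reaction type is the chiral N,N'-dioxide–Sc(OTf)3-catalysed desymmetrisation of 3-substituted cyclobutanones with peracid. The five-membered lactone closes by ring enlargement, a 1,2-shift of carbon to oxygen within the four-membered ring, and not by an end-to-end cyclisation. C4 becomes a stereocentre because the chiral scandium complex selects one of the two diastereotopic ring CH2 groups, while the C7' centre is not touched. The step needs group selectivity, secured by the choice of ligand antipode (the two possible lactones are diastereomers, so a minor C4 epimer should be removable by chromatography), and chemoselectivity over the electron-rich arenes, secured by the strain-driven rate of cyclobutanone oxidation at low temperature; regiochemistry is no issue because both candidates for migration are CH2 groups.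

**Step 6**
Reactants: 11 [4-(benzyloxy)-3-methoxyphenyl]methanol
Product: 12 1-(benzyloxy)-4-(bromomethyl)-2-methoxybenzene
Conditions: PBr3, Et2O, 0 °C
Reagents that add atoms: phosphorus tribromide, BrP(Br)Br
Why: Conversion of an electron-rich benzylic alcohol into the bromide through its phosphite ester and bromide displacement; the product is used directly in step 7.

**Step 7**
Reactants: 10 (4R)-4-{(R)-[4-(benzyloxy)-3-methoxyphenyl][(tert-butyldimethylsilyl)oxy]methyl}oxolan-2-one; 12 1-(benzyloxy)-4-(bromomethyl)-2-methoxybenzene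
Product: 14 (3R,4R)-3-[4-(benzyloxy)-3-methoxybenzyl]-4-{(R)-[4-(benzyloxy)-3-methoxyphenyl][(tert-butyldimethylsilyl)oxy]methyl}oxolan-2-one, via lithium enolate 13 (not isolated)
Conditions: LiN(SiMe3)2, THF, −78 °C; then 12, DMPU, −78 to −30 °C
Reagents that add atoms: none
Why: Lactone enolate alkylation, in which the benzylic bromide should approach the face of the enolate opposite the bulky C4 substituent and so set C3 as R (3,4-trans, also the thermodynamically preferred arrangement).

**Step 8**
Reactants: 14 (3R,4R)-3-[4-(benzyloxy)-3-methoxybenzyl]-4-{(R)-[4-(benzyloxy)-3-methoxyphenyl][(tert-butyldimethylsilyl)oxy]methyl}oxolan-2-one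
Product: 15 (3R,4R)-3-(4-hydroxy-3-methoxybenzyl)-4-{(R)-[(tert-butyldimethylsilyl)oxy](4-hydroxy-3-methoxyphenyl)methyl}oxolan-2-one
Conditions: H2 (1 atm), Pd/C, EtOAc, rt
Reagents that add atoms: none
Why: Hydrogenolysis of the two aryl benzyl ethers in neutral ethyl acetate, where the bulky silyl ether should shield the C7'–O bond from reductive cleavage; the reaction is stopped once two equivalents of hydrogen are taken up.

**Step 9**
Reactants: 15 (3R,4R)-3-(4-hydroxy-3-methoxybenzyl)-4-{(R)-[(tert-butyldimethylsilyl)oxy](4-hydroxy-3-methoxyphenyl)methyl}oxolan-2-one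
Product: 16 5-allohydroxymatairesinol, (3R,4R)-3-(4-hydroxy-3-methoxybenzyl)-4-[(R)-hydroxy(4-hydroxy-3-methoxyphenyl)methyl]oxolan-2-one
Conditions: Bu4NF, AcOH, THF, 0 °C to rt
Reagents that add atoms: none
Why: Fluoride desilylation buffered with acetic acid, so that no free alkoxide or phenoxide is present to cause translactonisation, C3 epimerisation or quinone methide formation at C7'.

**Compound list**

1 | 1-(benzyloxy)-4-bromo-2-methoxybenzene | COc1cc(Br)ccc1OCc1ccccc1 | starting material
2 | 3-methylidenecyclobutane-1-carbonitrile | C=C1CC(C#N)C1 | starting material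
3 | [4-(benzyloxy)-3-methoxyphenyl]magnesium bromide | COc1cc([Mg]Br)ccc1OCc1ccccc1 | intermediate
4 | bromomagnesium ketimide of 5 | COc1cc(C(=N[Mg]Br)C2CC(=C)C2)ccc1OCc1ccccc1 | intermediate
5 | [4-(benzyloxy)-3-methoxyphenyl](3-methylidenecyclobutyl)methanone | COc1cc(C(=O)C2CC(=C)C2)ccc1OCc1ccccc1 | intermediate
6 | (R)-[4-(benzyloxy)-3-methoxyphenyl](3-methylidenecyclobutyl)methanol | C=C1CC(C1)[C@@H](O)c1ccc(OCc2ccccc2)c(OC)c1 | intermediate
7 | {(R)-[4-(benzyloxy)-3-methoxyphenyl](3-methylidenecyclobutyl)methoxy}(tert-butyl)dimethylsilane | C=C1CC(C1)[C@@H](O[Si](C)(C)C(C)(C)C)c1ccc(OCc2ccccc2)c(OC)c1 | intermediate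
8 | 3-{(R)-[4-(benzyloxy)-3-methoxyphenyl][(tert-butyldimethylsilyl)oxy]methyl}cyclobutan-1-one | O=C1CC(C1)[C@@H](O[Si](C)(C)C(C)(C)C)c1ccc(OCc2ccccc2)c(OC)c1 | intermediate
9 | Criegee adduct of 8 with mCPBA (1-hydroxycyclobutyl 3-chloroperbenzoate, ring configuration not defined) | OC1(OOC(=O)c2cccc(Cl)c2)CC(C1)[C@@H](O[Si](C)(C)C(C)(C)C)c1ccc(OCc2ccccc2)c(OC)c1 | intermediate
10 | (4R)-4-{(R)-[4-(benzyloxy)-3-methoxyphenyl][(tert-butyldimethylsilyl)oxy]methyl}oxolan-2-one | O=C1OC[C@@H](C1)[C@@H](O[Si](C)(C)C(C)(C)C)c1ccc(OCc2ccccc2)c(OC)c1 | intermediate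
11 | [4-(benzyloxy)-3-methoxyphenyl]methanol | COc1cc(CO)ccc1OCc1ccccc1 | starting material
12 | 1-(benzyloxy)-4-(bromomethyl)-2-methoxybenzene | COc1cc(CBr)ccc1OCc1ccccc1 | intermediate
13 | lithium enolate of lactone 10 | [Li]OC1=C[C@H](CO1)[C@@H](O[Si](C)(C)C(C)(C)C)c1ccc(OCc2ccccc2)c(OC)c1 | intermediate
14 | (3R,4R)-3-[4-(benzyloxy)-3-methoxybenzyl]-4-{(R)-[4-(benzyloxy)-3-methoxyphenyl][(tert-butyldimethylsilyl)oxy]methyl}oxolan-2-one | COc1cc(C[C@H]2C(=O)OC[C@@H]2[C@@H](O[Si](C)(C)C(C)(C)C)c2ccc(OCc3ccccc3)c(OC)c2)ccc1OCc1ccccc1 | intermediate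
15 | (3R,4R)-3-(4-hydroxy-3-methoxybenzyl)-4-{(R)-[(tert-butyldimethylsilyl)oxy](4-hydroxy-3-methoxyphenyl)methyl}oxolan-2-one | COc1cc(C[C@H]2C(=O)OC[C@@H]2[C@@H](O[Si](C)(C)C(C)(C)C)c2ccc(O)c(OC)c2)ccc1O | intermediate
16 | 5-allohydroxymatairesinol, (3R,4R)-3-(4-hydroxy-3-methoxybenzyl)-4-[(R)-hydroxy(4-hydroxy-3-methoxyphenyl)methyl]oxolan-2-one | COc1cc(C[C@H]2C(=O)OC[C@@H]2[C@@H](O)c2ccc(O)c(OC)c2)ccc1O | target

**Step count**

Total steps: 9. Longest linear sequence: 8 (steps 1, 2, 3, 4, 5, 7, 8, 9); step 6 is a one-step side branch.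

**Steps most likely to fail**

1. Step 5. The catalyst may fail to distinguish the two ring CH2 groups, through a mismatched pairing with the C7' centre or a side chain too bulky for the chiral pocket, so that migration is unselective. The fallback makes the same selection with a chiral base instead of a chiral oxidant. It sets out from 8: deprotonation with C2-symmetric lithium bis(1-phenylethyl)amide (enantiomer chosen for the configuration of F1) in THF at −100 °C with Me3SiCl present would give the silyl enol ether trimethyl{[(3R)-3-{(R)-[4-(benzyloxy)-3-methoxyphenyl][(tert-butyldimethylsilyl)oxy]methyl}cyclobut-1-en-1-yl]oxy}silane F1. Ozonolysis (O3, CH2Cl2/MeOH, −78 °C, stopped at the first sign of excess ozone) with NaBH4 work-up would give the hydroxy acid (3R)-4-hydroxy-3-{(R)-[4-(benzyloxy)-3-methoxyphenyl][(tert-butyldimethylsilyl)oxy]methyl}butanoic acid F2. Mitsunobu lactonisation (PPh3, DIAD, THF) would then close the same O1–C5 bond and come back to the route at 10.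

2. Step 2. The oxazaborolidine may discriminate poorly between the cyclobutyl and aryl groups (erosion of enantioselectivity at C7'), or the borane may attack the exocyclic alkene. The fallback builds the carbinol centre by C–C bond formation instead of reduction. It sets out from 2: iBu2AlH (toluene, −78 °C, aqueous acid work-up) would give 3-methylidenecyclobutane-1-carbaldehyde F3. Enantioselective aryl transfer from the arylzinc species made from 4-(benzyloxy)-3-methoxyphenylboronic acid (OB(O)c1ccc(OCc2ccccc2)c(OC)c1) and Et2Zn, catalysed by a chiral amino alcohol such as 3-exo-morpholinoisoborneol (antipode chosen for the R carbinol), would come back to the route at 6, bypassing compounds 3 to 5.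

3. Step 7. The hindered enolate may alkylate sluggishly, be alkylated twice, or show poor facial selectivity at C3. The fallback replaces the SN2 alkylation by an aldol condensation and reduction. It sets out from 10: the lithium enolate and 4-(benzyloxy)-3-methoxybenzaldehyde (COc1cc(C=O)ccc1OCc1ccccc1) would give the trans aldol adduct (3S,4R)-3-{[4-(benzyloxy)-3-methoxyphenyl](hydroxy)methyl}-4-{(R)-[4-(benzyloxy)-3-methoxyphenyl][(tert-butyldimethylsilyl)oxy]methyl}oxolan-2-one F4 as a mixture of carbinol epimers. MsCl/Et3N and then DBU would give the (E)-benzylidene lactone F5. Hydrogenation (H2, Pd/C, EtOAc) would saturate the alkene and remove both benzyl ethers, giving 15 together with its cis C3 epimer F6. DBU in toluene would equilibrate F6 to the trans lactone, so the fallback comes back to the route at 15 and step 8 is not needed.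

**Further compounds**

F1 | step 5 | trimethyl{[(3R)-3-{(R)-[4-(benzyloxy)-3-methoxyphenyl][(tert-butyldimethylsilyl)oxy]methyl}cyclobut-1-en-1-yl]oxy}silane | C[Si](C)(C)OC1=C[C@@H](C1)[C@@H](O[Si](C)(C)C(C)(C)C)c1ccc(OCc2ccccc2)c(OC)c1
F2 | step 5 | (3R)-4-hydroxy-3-{(R)-[4-(benzyloxy)-3-methoxyphenyl][(tert-butyldimethylsilyl)oxy]methyl}butanoic acid | OC(=O)C[C@H](CO)[C@@H](O[Si](C)(C)C(C)(C)C)c1ccc(OCc2ccccc2)c(OC)c1
F3 | step 2 | 3-methylidenecyclobutane-1-carbaldehyde | C=C1CC(C=O)C1
F4 | step 7 | (3S,4R)-3-{[4-(benzyloxy)-3-methoxyphenyl](hydroxy)methyl}-4-{(R)-[4-(benzyloxy)-3-methoxyphenyl][(tert-butyldimethylsilyl)oxy]methyl}oxolan-2-one (carbinol epimers) | COc1cc(C(O)[C@H]2C(=O)OC[C@@H]2[C@@H](O[Si](C)(C)C(C)(C)C)c2ccc(OCc3ccccc3)c(OC)c2)ccc1OCc1ccccc1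
F5 | step 7 | (3E,4R)-3-[4-(benzyloxy)-3-methoxybenzylidene]-4-{(R)-[4-(benzyloxy)-3-methoxyphenyl][(tert-butyldimethylsilyl)oxy]methyl}oxolan-2-one | COc1cc(/C=C2/C(=O)OC[C@@H]2[C@@H](O[Si](C)(C)C(C)(C)C)c2ccc(OCc3ccccc3)c(OC)c2)ccc1OCc1ccccc1
F6 | step 7 | (3S,4R)-3-(4-hydroxy-3-methoxybenzyl)-4-{(R)-[(tert-butyldimethylsilyl)oxy](4-hydroxy-3-methoxyphenyl)methyl}oxolan-2-one (cis C3 epimer of 15) | COc1cc(C[C@@H]2C(=O)OC[C@@H]2[C@@H](O[Si](C)(C)C(C)(C)C)c2ccc(O)c(OC)c2)ccc1O
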